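**Retrosynthetic overview**

- Pyridone C3–C(=O) bond: pyridyl Grignard reagent plus decalin aldehyde 17, then oxidation. Pyridone C5–C(OH) bond: 5-lithiopyridine plus epoxy ketone 10, attacking anti to the oxirane. The N–OH is carried as a pyridine N-oxide made before the alkene-bearing decalin arrives; both ring oxygens are carried as 2-(trimethylsilyl)ethyl ethers.
- Enabling feature: in the 7-oxabicyclo[4.1.0]heptane unit the two oxirane carbons sit α and β to the aryl carbinol carbon, so 10 is an α,β-epoxy ketone. Its C=O carbon and β-C–O carbon are 1,3-related, which is the imprint of a cyclopropanol bond.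
- The six-membered carbocycle is therefore made by ring expansion of the five-membered ring of bicyclo[3.1.0]hexan-1-ol 8: scission of the ring-fusion cyclopropane bond, O2 capture, oxirane closure. The silyloxy stereocentre steers both new centres.
- Cyclopropanol 8 comes from an intramolecular Kulinkovich reaction of silyloxy hexenoate 7 (from L-glutamic-acid-derived lactone 1). The decalin comes from an intramolecular Diels–Alder reaction of trienal 16 (from (R)-citronellal).
- Ring order: cyclopentane and cyclopropane (step 5), then cyclohexanone and oxirane (step 6); decalin rings A and B together (step 10); the pyridine ring is bought.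

Key step: step 6

Assumption: 28 is treated as the 1-hydroxy-2-pyridone tautomer drawn (tertiary OH cis, secondary OH trans to the oxirane oxygen); the carbinol centre made in step 15 is left undefined because step 16 removes it.

**Route**

Step 1
Reactants: 1 (5S)-5-(hydroxymethyl)oxolan-2-one
Product: 2 (2S)-5-oxooxolane-2-carbaldehyde
Conditions: Dess–Martin periodinane (1.2 equiv), NaHCO3, CH2Cl2, 0 °C → rt
Reagents that add atoms: none
Why: Dess–Martin oxidation of the primary alcohol stops at the aldehyde under buffered, non-basic conditions, so the α-oxygenated stereocentre should not epimerise.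

Step 2
Reactants: 2 (2S)-5-oxooxolane-2-carbaldehyde
Product: 3 (5S)-5-ethenyloxolan-2-one
Conditions: Ph3PCH3Br (1.1 equiv), KN(SiMe3)2 (1.05 equiv), THF, −78 → 0 °C
Reagents that add atoms: methyltriphenylphosphonium bromide, C[P+](c1ccccc1)(c1ccccc1)c1ccccc1.[Br-]
Why: Wittig methylenation with the salt-free non-stabilised ylide at low temperature should be faster than attack on the lactone or α-epimerisation.

Step 3
Reactants: 3 (5S)-5-ethenyloxolan-2-one
Product: 6 (4S)-4-[(tert-butyldimethylsilyl)oxy]hex-5-enoic acid, via potassium hydroxy carboxylate 4 (not isolated), via silyl ester silyl ether 5 (not isolated)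
Conditions: KOH (1.05 equiv), MeOH/H2O, rt, evaporate; TBSCl (2.5 equiv), imidazole, DMF, rt; then K2CO3 (cat.), MeOH/THF/H2O, rt; citric acid work-up
Reagents that add atoms: potassium hydroxide, [K+].[OH-]; tert-butyldimethylsilyl chloride, CC(C)(C)[Si](C)(C)Cl
Why: Saponification opens the γ-lactone, double silylation caps the alcohol before it can relactonise, and mild methanolysis cleaves only the labile silyl ester, leaving the stereocentre untouched.

Step 4
Reactants: 6 (4S)-4-[(tert-butyldimethylsilyl)oxy]hex-5-enoic acid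
Product: 7 methyl (4S)-4-[(tert-butyldimethylsilyl)oxy]hex-5-enoate
Conditions: MeI (1.5 equiv), K2CO3 (1.5 equiv), DMF, rt
Reagents that add atoms: iodomethane, CI
Why: SN2 O-alkylation of the carboxylate gives the methyl ester needed for the Kulinkovich reaction without acid that would remove the silyl ether.

Step 5
Reactants: 7 methyl (4S)-4-[(tert-butyldimethylsilyl)oxy]hex-5-enoate
Product: 8 (4S)-4-[(tert-butyldimethylsilyl)oxy]bicyclo[3.1.0]hexan-1-ol (cis-fused, both orientations of the cyclopropane relative to C4)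
Conditions: Ti(OiPr)4 (1.0 equiv), c-C5H9MgCl (2.2 equiv, slow addition), Et2O/THF, 0 °C → rt
Reagents that add atoms: none
Why: Intramolecular Kulinkovich reaction: the titanacyclopropane formed by ligand exchange with the terminal alkene adds to the ester (five-membered ring), methoxide leaves and the remaining C–Ti bond closes the cyclopropanol; the ring fusion must be cis, and both diastereomers are usable because C1 and C5 lose their configuration in step 6.

Step 6
Reactants: 8 (4S)-4-[(tert-butyldimethylsilyl)oxy]bicyclo[3.1.0]hexan-1-ol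
Product: 10 (1R,5S,6S)-5-[(tert-butyldimethylsilyl)oxy]-7-oxabicyclo[4.1.0]heptan-2-one, via β-hydroperoxy ketone 9 (not isolated)
Conditions: Mn(acac)3 (5 mol%), O2 (1 atm), benzene, rt; then KOH (0.5 equiv), MeOH, 0 °C
Reagents that add atoms: dioxygen, O=O
Why: Proposed new method: the manganese catalyst and O2 should turn the cyclopropanol into its oxyl radical, which cleaves the strained ring-fusion bond C1–C5 to give the ring-expanded secondary 3-oxocyclohexyl radical; O2 capture gives hydroperoxide 9, and base lets the α-keto carbanion displace hydroxide at the peroxide oxygen bound to the β-carbon, so ring expansion, ketone and oxirane arise in one flask. The closest known reaction types are the manganese-catalysed aerobic opening of monocyclic cyclopropanols to β-peroxy ketones that give α,β-epoxy ketones with base, and the Saegusa–Ito ring expansion of 1-siloxybicyclo[n.1.0]alkanes through the same internal-bond scission; their combination on a fused cyclopropanol is the untested part. The six-membered ring is not closed by cyclisation but formed by merging the five- and three-membered rings, and the oxirane closes 3-exo-tet at oxygen and is necessarily cis-fused. The two new stereocentres (oxirane carbons C1 and C6 of 10) are controlled by the C5 silyloxy group: O2 should add anti to it, and because the β-peroxy enolate is the Weitz–Scheffer intermediate, reversible loss and re-addition of hydroperoxide through the enone should funnel any syn isomer to the trans epoxide. The step needs internal over external cyclopropane scission, secured by the more stable secondary ring radical and the relief of bicyclic strain, and oxirane closure over Kornblum–DeLaMare fragmentation, secured by the higher acidity of the α-keto C–H.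

Step 7
Reactants: 11 (3R)-3,7-dimethyloct-6-enal
Product: 13 (2E,4E,7R)-7,11-dimethyldodeca-2,4,10-triene, via (4Z)-triene isomer 12 (not isolated)
Conditions: [(2E)-but-2-en-1-yl]triphenylphosphonium bromide (1.2 equiv), n-BuLi (1.15 equiv), THF, −78 °C → rt; then I2 (5 mol%), hexane, daylight, rt
Reagents that add atoms: [(2E)-but-2-en-1-yl]triphenylphosphonium bromide, C/C=C/C[P+](c1ccccc1)(c1ccccc1)c1ccccc1.[Br-]
Why: Wittig olefination with the semistabilised crotyl ylide gives a 4E/4Z mixture, and iodine-catalysed equilibration should converge it on the (2E,4E)-diene needed for the cycloaddition, with C7 untouched.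

Step 8
Reactants: 13 (2E,4E,7R)-7,11-dimethyldodeca-2,4,10-triene
Product: 15 (4R,6E,8E)-4-methyldeca-6,8-dienal, via terminal epoxide 14 (not isolated)
Conditions: mCPBA (1.0 equiv), CH2Cl2, −20 °C; then H5IO6 (1.2 equiv), THF/H2O, 0 °C
Reagents that add atoms: 3-chloroperoxybenzoic acid, OOC(=O)c1cccc(Cl)c1
Why: The trialkyl-substituted alkene is the most nucleophilic π bond and should be epoxidised selectively by one equivalent of peracid, after which periodic acid hydrolyses and cleaves the epoxide to the aldehyde and acetone.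

Step 9
Reactants: 15 (4R,6E,8E)-4-methyldeca-6,8-dienal
Product: 16 (2E,6R,8E,10E)-6-methyldodeca-2,8,10-trienal
Conditions: Ph3P=CHCHO (1.2 equiv), toluene, 80 °C
Reagents that add atoms: (triphenylphosphoranylidene)acetaldehyde, O=CC=P(c1ccccc1)(c1ccccc1)c1ccccc1
Why: Wittig reaction with the stabilised formylmethylene ylide is E-selective and, with a small excess only, should stop after one homologation.

Step 10
Reactants: 16 (2E,6R,8E,10E)-6-methyldodeca-2,8,10-trienal
Product: 17 (1R,2R,4aS,6R,8aR)-2,6-dimethyl-1,2,4a,5,6,7,8,8a-octahydronaphthalene-1-carbaldehyde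
Conditions: Me2AlCl (1.1 equiv), CH2Cl2, −78 → −20 °C
Reagents that add atoms: none
Why: Lewis-acid-promoted intramolecular Diels–Alder reaction through the endo transition state with a chair-like four-carbon tether and the C6 methyl equatorial should give the trans ring fusion and the equatorial formyl group cis to the C2 methyl, all set relative to the (6R) centre.

Step 11
Reactants: 18 5-bromo-2,4-dichloropyridine
Product: 19 5-bromo-2,4-bis[2-(trimethylsilyl)ethoxy]pyridine
Conditions: Me3SiCH2CH2OH (2.5 equiv), NaH (2.6 equiv), DMF, 0 → 70 °C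
Reagents that add atoms: 2-(trimethylsilyl)ethanol, C[Si](C)(C)CCO
Why: Twofold SNAr: the alkoxide displaces the 4-chloride and, on warming, the 2-chloride (both activated by the ring nitrogen), while the 5-bromide is inert.

Step 12
Reactants: 19 5-bromo-2,4-bis[2-(trimethylsilyl)ethoxy]pyridine; 10 (1R,5S,6S)-5-[(tert-butyldimethylsilyl)oxy]-7-oxabicyclo[4.1.0]heptan-2-one
Product: 22 5-{(1R,2R,5S,6S)-5-[(tert-butyldimethylsilyl)oxy]-2-[(triethylsilyl)oxy]-7-oxabicyclo[4.1.0]heptan-2-yl}-2,4-bis[2-(trimethylsilyl)ethoxy]pyridine, via aryllithium 20 (not isolated), via lithium alkoxide 21 (not isolated)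
Conditions: n-BuLi (1.05 equiv), THF, −78 °C; 10, −78 °C; then TESOTf (1.3 equiv), 2,6-lutidine, −78 → 0 °C
Reagents that add atoms: triethylsilyl trifluoromethanesulfonate, CC[Si](CC)(CC)OS(=O)(=O)C(F)(F)F
Why: Bromine–lithium exchange and 1,2-addition of the aryllithium to the ketone on the face anti to the adjacent oxirane oxygen should set the carbinol centre with its oxygen cis to the epoxide and trans to the silyloxy group, and the tertiary alkoxide is capped in the same flask.

Step 13
Reactants: 22 (TES ether from step 12)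
Product: 23 3-bromo-5-{(1R,2R,5S,6S)-5-[(tert-butyldimethylsilyl)oxy]-2-[(triethylsilyl)oxy]-7-oxabicyclo[4.1.0]heptan-2-yl}-2,4-bis[2-(trimethylsilyl)ethoxy]pyridine
Conditions: NBS (1.05 equiv), NaHCO3, MeCN, 0 °C → rt, dark
Reagents that add atoms: N-bromosuccinimide, O=C1CCC(=O)N1Br
Why: Electrophilic aromatic bromination should go to C3, the only ring position ortho to both alkoxy groups, since C6 is unactivated.

Step 14
Reactants: 23 (3-bromopyridine from step 13)
Product: 24 3-bromo-5-{(1R,2R,5S,6S)-5-[(tert-butyldimethylsilyl)oxy]-2-[(triethylsilyl)oxy]-7-oxabicyclo[4.1.0]heptan-2-yl}-2,4-bis[2-(trimethylsilyl)ethoxy]pyridine 1-oxide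
Conditions: mCPBA (1.5 equiv), NaHCO3, CH2Cl2, 0 °C → rt
Reagents that add atoms: 3-chloroperoxybenzoic acid, OOC(=O)c1cccc(Cl)c1
Why: Peracid N-oxidation of the pyridine installs the future N–OH oxygen at the only stage where no alkene competes for the oxidant.

Step 15
Reactants: 24 (N-oxide from step 14); 17 (1R,2R,4aS,6R,8aR)-2,6-dimethyl-1,2,4a,5,6,7,8,8a-octahydronaphthalene-1-carbaldehyde
Product: 26 3-{[(1R,2R,4aS,6R,8aR)-2,6-dimethyl-1,2,4a,5,6,7,8,8a-octahydronaphthalen-1-yl](hydroxy)methyl}-5-{(1R,2R,5S,6S)-5-[(tert-butyldimethylsilyl)oxy]-2-[(triethylsilyl)oxy]-7-oxabicyclo[4.1.0]heptan-2-yl}-2,4-bis[2-(trimethylsilyl)ethoxy]pyridine 1-oxide (both carbinol epimers), via pyridylmagnesium chloride 25 (not isolated)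
Conditions: i-PrMgCl·LiCl (1.1 equiv), THF, −40 °C; then 17, LaCl3·2LiCl (0.3 equiv), −40 → 0 °C; aq. NH4Cl
Reagents that add atoms: none
Why: Bromine–magnesium exchange with the turbo-Grignard reagent (a known reaction of bromopyridine N-oxides, helped here by two ortho alkoxy groups) followed by 1,2-addition to the aldehyde forms the last C–C bond; the new carbinol centre is a mixture that step 16 erases.

Step 16
Reactants: 26 (carbinol from step 15)
Product: 27 [(1R,2R,4aS,6R,8aR)-2,6-dimethyl-1,2,4a,5,6,7,8,8a-octahydronaphthalen-1-yl]{5-[(1R,2R,5S,6S)-5-[(tert-butyldimethylsilyl)oxy]-2-[(triethylsilyl)oxy]-7-oxabicyclo[4.1.0]heptan-2-yl]-1-oxido-2,4-bis[2-(trimethylsilyl)ethoxy]pyridin-1-ium-3-yl}methanone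
Conditions: Dess–Martin periodinane (1.5 equiv), NaHCO3, CH2Cl2, 0 °C → rt
Reagents that add atoms: none
Why: Buffered Dess–Martin oxidation of the secondary alcohol to the aryl ketone should leave epoxide, silyl ethers, N-oxide and alkene untouched, and the α-centre of the decalin already carries the acyl group in the favoured equatorial position.

Step 17
Reactants: 27 (ketone from step 16)
Product: 28 5-[(1R,2R,5S,6R)-2,5-dihydroxy-7-oxabicyclo[4.1.0]heptan-2-yl]-3-[(1R,2R,4aS,6R,8aR)-2,6-dimethyl-1,2,4a,5,6,7,8,8a-octahydronaphthalene-1-carbonyl]-1,4-dihydroxypyridin-2(1H)-one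
Conditions: TBAF (6 equiv), AcOH (6 equiv), THF, 0 → 40 °C
Reagents that add atoms: none
Why: Fluoride-induced global desilylation cleaves the TES and TBS ethers and fragments both 2-(trimethylsilyl)ethyl ethers (ethene and Me3SiF), the freed 2-oxidopyridine N-oxide is the 1-hydroxy-2-pyridone tautomer, and the acetic acid buffer should suppress Payne rearrangement of the epoxy alcohol.

**Compound list**

1 | (5S)-5-(hydroxymethyl)oxolan-2-one | OC[C@@H]1CCC(=O)O1 | starting material
2 | (2S)-5-oxooxolane-2-carbaldehyde | O=C[C@@H]1CCC(=O)O1 | intermediate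
3 | (5S)-5-ethenyloxolan-2-one | C=C[C@@H]1CCC(=O)O1 | intermediate
4 | potassium (4S)-4-hydroxyhex-5-enoate | [K+].[O-]C(=O)CC[C@H](O)C=C | intermediate (not isolated)
5 | tert-butyldimethylsilyl (4S)-4-[(tert-butyldimethylsilyl)oxy]hex-5-enoate | CC(C)(C)[Si](C)(C)OC(=O)CC[C@H](O[Si](C)(C)C(C)(C)C)C=C | intermediate (not isolated)
6 | (4S)-4-[(tert-butyldimethylsilyl)oxy]hex-5-enoic acid | OC(=O)CC[C@H](O[Si](C)(C)C(C)(C)C)C=C | intermediate
7 | methyl (4S)-4-[(tert-butyldimethylsilyl)oxy]hex-5-enoate | COC(=O)CC[C@H](O[Si](C)(C)C(C)(C)C)C=C | intermediate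
8 | (4S)-4-[(tert-butyldimethylsilyl)oxy]bicyclo[3.1.0]hexan-1-ol (cis-fused, both ring-fusion diastereomers) | OC12CC[C@H](O[Si](C)(C)C(C)(C)C)C1C2 | intermediate
9 | (4S)-4-[(tert-butyldimethylsilyl)oxy]-3-hydroperoxycyclohexan-1-one (C3 epimers) | O=C1CC[C@H](O[Si](C)(C)C(C)(C)C)C(OO)C1 | intermediate (not isolated)
10 | (1R,5S,6S)-5-[(tert-butyldimethylsilyl)oxy]-7-oxabicyclo[4.1.0]heptan-2-one (oxirane trans to the silyloxy group) | O=C1CC[C@H](O[Si](C)(C)C(C)(C)C)[C@H]2O[C@H]21 | intermediate
11 | (3R)-3,7-dimethyloct-6-enal, (R)-citronellal | C[C@H](CCC=C(C)C)CC=O | starting material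
12 | (2E,4Z,7R)-7,11-dimethyldodeca-2,4,10-triene | C[C@H](CCC=C(C)C)C/C=C\C=C\C | intermediate (not isolated)
13 | (2E,4E,7R)-7,11-dimethyldodeca-2,4,10-triene | C[C@H](CCC=C(C)C)C/C=C/C=C/C | intermediate
14 | 2,2-dimethyl-3-[(3R,5E,7E)-3-methylnona-5,7-dien-1-yl]oxirane (both oxirane epimers) | C[C@H](CCC1OC1(C)C)C/C=C/C=C/C | intermediate (not isolated)
15 | (4R,6E,8E)-4-methyldeca-6,8-dienal | C[C@H](CCC=O)C/C=C/C=C/C | intermediate
16 | (2E,6R,8E,10E)-6-methyldodeca-2,8,10-trienal | C[C@H](CC/C=C/C=O)C/C=C/C=C/C | intermediate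
17 | (1R,2R,4aS,6R,8aR)-2,6-dimethyl-1,2,4a,5,6,7,8,8a-octahydronaphthalene-1-carbaldehyde | C[C@@H]1CC[C@H]2[C@H](C=O)[C@H](C)C=C[C@@H]2C1 | intermediate
18 | 5-bromo-2,4-dichloropyridine | Clc1cc(Cl)c(Br)cn1 | starting material
19 | 5-bromo-2,4-bis[2-(trimethylsilyl)ethoxy]pyridine | C[Si](C)(C)CCOc1cc(OCC[Si](C)(C)C)c(Br)cn1 | intermediate
20 | {4,6-bis[2-(trimethylsilyl)ethoxy]pyridin-3-yl}lithium | [Li]c1cnc(OCC[Si](C)(C)C)cc1OCC[Si](C)(C)C | intermediate (not isolated)
21 | lithium (1R,2R,5S,6S)-2-{4,6-bis[2-(trimethylsilyl)ethoxy]pyridin-3-yl}-5-[(tert-butyldimethylsilyl)oxy]-7-oxabicyclo[4.1.0]heptan-2-olate | C[Si](C)(C)CCOc1cc(OCC[Si](C)(C)C)c(cn1)[C@]2([O-])CC[C@H](O[Si](C)(C)C(C)(C)C)[C@H]3O[C@H]32.[Li+] | intermediate (not isolated)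
22 | 5-{(1R,2R,5S,6S)-5-[(tert-butyldimethylsilyl)oxy]-2-[(triethylsilyl)oxy]-7-oxabicyclo[4.1.0]heptan-2-yl}-2,4-bis[2-(trimethylsilyl)ethoxy]pyridine | C[Si](C)(C)CCOc1cc(OCC[Si](C)(C)C)c(cn1)[C@]2(O[Si](CC)(CC)CC)CC[C@H](O[Si](C)(C)C(C)(C)C)[C@H]3O[C@H]32 | intermediate
23 | 3-bromo derivative of 22 | C[Si](C)(C)CCOc1c(Br)c(OCC[Si](C)(C)C)c(cn1)[C@]2(O[Si](CC)(CC)CC)CC[C@H](O[Si](C)(C)C(C)(C)C)[C@H]3O[C@H]32 | intermediate
24 | 1-oxide of 23 | C[Si](C)(C)CCOc1c(Br)c(OCC[Si](C)(C)C)c(c[n+]1[O-])[C@]2(O[Si](CC)(CC)CC)CC[C@H](O[Si](C)(C)C(C)(C)C)[C@H]3O[C@H]32 | intermediate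
25 | 3-(chloromagnesio) analogue of 24 | C[Si](C)(C)CCOc1c([Mg]Cl)c(OCC[Si](C)(C)C)c(c[n+]1[O-])[C@]2(O[Si](CC)(CC)CC)CC[C@H](O[Si](C)(C)C(C)(C)C)[C@H]3O[C@H]32 | intermediate (not isolated)
26 | 3-{[(1R,2R,4aS,6R,8aR)-2,6-dimethyloctahydronaphthalen-1-yl](hydroxy)methyl}pyridine 1-oxide, fully silyl-protected (both carbinol epimers) | C[C@@H]1CC[C@H]2[C@H](C(O)c3c(OCC[Si](C)(C)C)c([C@]4(O[Si](CC)(CC)CC)CC[C@H](O[Si](C)(C)C(C)(C)C)[C@H]5O[C@H]54)c[n+]([O-])c3OCC[Si](C)(C)C)[C@H](C)C=C[C@@H]2C1 | intermediate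
27 | corresponding aryl decalinyl ketone, pyridine 1-oxide, fully silyl-protected | C[C@@H]1CC[C@H]2[C@H](C(=O)c3c(OCC[Si](C)(C)C)c([C@]4(O[Si](CC)(CC)CC)CC[C@H](O[Si](C)(C)C(C)(C)C)[C@H]5O[C@H]54)c[n+]([O-])c3OCC[Si](C)(C)C)[C@H](C)C=C[C@@H]2C1 | intermediate
28 | 5-[(1R,2R,5S,6R)-2,5-dihydroxy-7-oxabicyclo[4.1.0]heptan-2-yl]-3-[(1R,2R,4aS,6R,8aR)-2,6-dimethyl-1,2,4a,5,6,7,8,8a-octahydronaphthalene-1-carbonyl]-1,4-dihydroxypyridin-2(1H)-one | C[C@@H]1CC[C@H]2[C@H](C(=O)c3c(O)c([C@]4(O)CC[C@H](O)[C@H]5O[C@H]54)cn(O)c3=O)[C@H](C)C=C[C@@H]2C1 | target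

**Summary**

Total step count: 17.
Longest linear sequence: 12 steps (steps 1–6, then 12–17).

**Steps most likely to fail**

1. Step 6 (bears the label). The oxyl radical may cleave the external cyclopropane bond, the peroxide may fragment instead of closing the oxirane, or oxygen capture may show poor facial control. Fallback from 8 back to 10 with known reactions: FeCl3 in DMF at 0 °C (Saegusa–Ito-type oxidative ring expansion) would turn cyclopropanol 8 into (4S)-4-[(tert-butyldimethylsilyl)oxy]-3-chlorocyclohexan-1-one F1. NaOAc in MeOH would then eliminate HCl to give (4S)-4-[(tert-butyldimethylsilyl)oxy]cyclohex-2-en-1-one F2. Weitz–Scheffer epoxidation (H2O2, NaOH, MeOH, 0 °C), anti to the silyloxy group, would return to epoxy ketone 10.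

2. Step 15. Deprotonation next to the N-oxide may outrun bromine–magnesium exchange, or the hindered Grignard reagent may fail to add to the α-branched aldehyde. Fallback from 22 to 28, making the N–O bond last: 22 would be lithiated at C3 with lithium 2,2,6,6-tetramethylpiperidide (THF, −78 °C) and added to aldehyde 17 to give the protected pyridyl carbinol F3. Dess–Martin oxidation would give the protected pyridyl ketone F4, and TBAF/AcOH would remove all silicon groups to give the N–H pyridone F5. F5 would be persilylated with N,O-bis(trimethylsilyl)acetamide to the tetrakis(trimethylsilyl) derivative F6 and oxidised at nitrogen with MoO5·pyridine·HMPA (the oxidation of O-silylated lactams to hydroxamic acids); methanolic work-up would give 28. This oxidation runs in the presence of the decalin alkene, which is its own weak point.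

3. Step 5. The titanacyclopropane may eliminate the allylic silyloxy group, or ligand exchange may stall, instead of closing onto the ester. Fallback from 6 back to 8: MeLi (2.2 equiv, Et2O) would convert acid 6 into (5S)-5-[(tert-butyldimethylsilyl)oxy]hept-6-en-2-one F7. LiN(iPr)2 and TMSCl at −78 °C would give the kinetic enol ether tert-butyldimethyl{[(3S)-6-[(trimethylsilyl)oxy]hepta-1,6-dien-3-yl]oxy}silane F8. Ring-closing metathesis with the second-generation Grubbs catalyst would give tert-butyldimethyl{[(1S)-3-[(trimethylsilyl)oxy]cyclopent-2-en-1-yl]oxy}silane F9. Simmons–Smith cyclopropanation (Et2Zn, CH2I2) would give (4S)-4-[(tert-butyldimethylsilyl)oxy]-1-[(trimethylsilyl)oxy]bicyclo[3.1.0]hexane F10, and K2CO3 in MeOH would free cyclopropanol 8.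

Further compounds

F1 | step 6 | (4S)-4-[(tert-butyldimethylsilyl)oxy]-3-chlorocyclohexan-1-one (C3 epimers) | O=C1CC[C@H](O[Si](C)(C)C(C)(C)C)C(Cl)C1
F2 | step 6 | (4S)-4-[(tert-butyldimethylsilyl)oxy]cyclohex-2-en-1-one | O=C1CC[C@H](O[Si](C)(C)C(C)(C)C)C=C1
F3 | step 15 | protected pyridyl carbinol (analogue of 26 without the N-oxide, both carbinol epimers) | C[C@@H]1CC[C@H]2[C@H](C(O)c3c(OCC[Si](C)(C)C)c([C@]4(O[Si](CC)(CC)CC)CC[C@H](O[Si](C)(C)C(C)(C)C)[C@H]5O[C@H]54)cnc3OCC[Si](C)(C)C)[C@H](C)C=C[C@@H]2C1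
F4 | step 15 | protected pyridyl ketone (analogue of 27 without the N-oxide) | C[C@@H]1CC[C@H]2[C@H](C(=O)c3c(OCC[Si](C)(C)C)c([C@]4(O[Si](CC)(CC)CC)CC[C@H](O[Si](C)(C)C(C)(C)C)[C@H]5O[C@H]54)cnc3OCC[Si](C)(C)C)[C@H](C)C=C[C@@H]2C1
F5 | step 15 | 5-[(1R,2R,5S,6R)-2,5-dihydroxy-7-oxabicyclo[4.1.0]heptan-2-yl]-3-[(1R,2R,4aS,6R,8aR)-2,6-dimethyl-1,2,4a,5,6,7,8,8a-octahydronaphthalene-1-carbonyl]-4-hydroxypyridin-2(1H)-one | C[C@@H]1CC[C@H]2[C@H](C(=O)c3c(O)c([C@]4(O)CC[C@H](O)[C@H]5O[C@H]54)c[nH]c3=O)[C@H](C)C=C[C@@H]2C1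
F6 | step 15 | tetrakis(trimethylsilyl) derivative of F5 (2-silyloxypyridine form, not isolated) | C[C@@H]1CC[C@H]2[C@H](C(=O)c3c(O[Si](C)(C)C)c([C@]4(O[Si](C)(C)C)CC[C@H](O[Si](C)(C)C)[C@H]5O[C@H]54)cnc3O[Si](C)(C)C)[C@H](C)C=C[C@@H]2C1
F7 | step 5 | (5S)-5-[(tert-butyldimethylsilyl)oxy]hept-6-en-2-one | CC(=O)CC[C@H](O[Si](C)(C)C(C)(C)C)C=C
F8 | step 5 | tert-butyldimethyl{[(3S)-6-[(trimethylsilyl)oxy]hepta-1,6-dien-3-yl]oxy}silane | C=C(O[Si](C)(C)C)CC[C@H](O[Si](C)(C)C(C)(C)C)C=C
F9 | step 5 | tert-butyldimethyl{[(1S)-3-[(trimethylsilyl)oxy]cyclopent-2-en-1-yl]oxy}silane | C1C[C@H](O[Si](C)(C)C(C)(C)C)C=C1O[Si](C)(C)C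
F10 | step 5 | (4S)-4-[(tert-butyldimethylsilyl)oxy]-1-[(trimethylsilyl)oxy]bicyclo[3.1.0]hexane | C[Si](C)(C)OC12CC[C@H](O[Si](C)(C)C(C)(C)C)C1C2
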